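**Plan**

1. The C–OOH and C–OH bonds on the quinone are cut back to the two C–OMe bonds of a 2,5-dimethoxy-3,6-bis(indol-3-yl)-1,4-benzoquinone, and that quinone to its tetramethoxybenzene.
2. Enabling feature: each indole is joined to the central six-membered ring through C3 and has hydrogen at C2. Each pyrrole ring (N1, C2, C3, C3a, C7a) is therefore cut at N1–C2 and C3–C3a, leaving 2-bromo-4-prenylaniline and a silylethynyl arm (future C2 and C3) on the core.
3. The alkyne arms are cut from the core at the aryl–alkynyl bonds (diiodide plus trimethylsilylacetylene). The prenyl group is cut from the aniline at the aryl–CH2 bond.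
4. Forward: the central carbocycle is present from the first step. Both pyrrole rings close in one operation on the bis-alkyne. C2 desilylation, oxidation to the quinone and two successive C–O exchanges complete the molecule.
5. Stereochemistry: the target has no stereocentre and no E/Z alkene (each prenyl alkene carries two methyl groups), so only regiochemistry has to be controlled.

Key step: step 4

Remark: 11 may exist as slowly interconverting rotamers about its two aryl–indole bonds; these converge at 13 and are treated as one compound.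

**Route**

Step 1
Reactants: 1 1,2,4,5-tetramethoxybenzene
Product: 3 1,4-diiodo-2,3,5,6-tetramethoxybenzene, via 3-iodo-1,2,4,5-tetramethoxybenzene 2 (not isolated)
Conditions: NIS (2.3 equiv), TFA (cat.), MeCN, 0 °C to rt, dark
Reagents that add atoms: N-iodosuccinimide, O=C1CCC(=O)N1I
Why: Electrophilic aromatic iodination (SEAr) with the iodonium equivalent from NIS and acid: the only two ring C–H positions each lie between two methoxy groups and are strongly activated, and this mild halogen source should not oxidise the arene to the quinone.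

Step 2
Reactants: 3 1,4-diiodo-2,3,5,6-tetramethoxybenzene; 4 trimethylsilylacetylene (2.5 equiv)
Product: 6 1,4-bis(trimethylsilylethynyl)-2,3,5,6-tetramethoxybenzene, via 1-iodo-4-(trimethylsilylethynyl)-2,3,5,6-tetramethoxybenzene 5 (not isolated)
Conditions: PdCl2(PPh3)2 (5 mol%), CuI (10 mol%), Et3N, THF, 60 °C, argon
Reagents that add atoms: none
Why: Twofold Sonogashira coupling: oxidative addition at the aryl C–I bonds should be feasible despite the flanking methoxy groups because iodide is the most reactive halide and the incoming copper acetylide is linear and undemanding, while the silyl cap blocks the other alkyne terminus.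

Step 3
Reactants: 7 2-bromo-4-iodoaniline; 8 prenylboronic acid pinacol ester (1.05 equiv)
Product: 9 2-bromo-4-(3-methylbut-2-enyl)aniline
Conditions: (IPent)PdCl2(3-chloropyridine) (2 mol%; IPent = 1,3-bis[2,6-di(pentan-3-yl)phenyl]imidazol-2-ylidene), aq. KOH, THF, 50 °C
Reagents that add atoms: none
Why: Suzuki–Miyaura sp2–sp3 coupling in which oxidative addition should occur at the C–I bond well before the C–Br bond that is flanked and deactivated by the amino group, and the bulky carbene ligand keeps palladium on the unsubstituted CH2 terminus of the prenyl group so that reductive elimination gives the linear 3-methylbut-2-enyl isomer and not the 1,1-dimethylallyl one.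

Step 4
Reactants: 6 1,4-bis(trimethylsilylethynyl)-2,3,5,6-tetramethoxybenzene; 9 2-bromo-4-(3-methylbut-2-enyl)aniline (2.4 equiv)
Product: 11 1,4-bis[5-(3-methylbut-2-enyl)-2-(trimethylsilyl)-1H-indol-3-yl]-2,3,5,6-tetramethoxybenzene, via mono-annulated indolyl silylalkyne 10 (not isolated)
Conditions: Pd(OAc)2 (10 mol%), P(t-Bu)3·HBF4 (20 mol%), Cy2NMe (5 equiv), 1,4-dioxane, 80 °C, argon
Reagents that add atoms: none
Why: Larock heteroannulation run twice in one flask: zerovalent palladium carrying P(t-Bu)3 inserts into the C–Br bond of 9, the arylpalladium bromide adds syn across a silylalkyne of 6 so that the aryl carbon (future C3a) bonds to the alkyne carbon bearing the central ring and palladium to the silicon-bearing carbon, the aniline nitrogen then binds palladium with loss of HBr to Cy2NMe, and C–N reductive elimination forms N1–C2. The closest known reaction type is the Larock indole synthesis of ortho-bromoanilines with aryl(trialkylsilyl)alkynes under Pd/P(t-Bu)3 catalysis. Each pyrrole ring closes by reductive elimination from a six-membered azapalladacycle (Pd, N, C7a, C3a, C3, C2) to the five-membered ring; the first annulation gives 10 and the same cycle on its remaining alkyne gives 11. No stereocentre is formed, and restricted rotation about the aryl–indole bonds of 11 disappears on desilylation. The step needs one orientation of alkyne insertion, and the bulk of the trimethylsilyl group together with its stabilisation of the adjacent C–Pd bond should place silicon next to nitrogen at C2 and the central ring at C3. The trisubstituted prenyl alkenes are too hindered for Heck insertion, the free NH2 needs no protection, and the hexasubstituted core has no C–H bond to palladate.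

Step 5
Reactants: 11 1,4-bis[5-(3-methylbut-2-enyl)-2-(trimethylsilyl)-1H-indol-3-yl]-2,3,5,6-tetramethoxybenzene
Product: 13 1,4-bis[5-(3-methylbut-2-enyl)-1H-indol-3-yl]-2,3,5,6-tetramethoxybenzene, via mono-desilylated bis-indole 12 (not isolated)
Conditions: Bu4NF (1 M in THF, 4 equiv), THF, 60 °C; aqueous work-up
Reagents that add atoms: none
Why: Fluoride-mediated ipso-protodesilylation of a C2-silylindole, a known follow-up to Larock annulations: fluoride attacks silicon and C2 is protonated by the water in the reagent, and the non-acidic medium leaves the prenyl alkenes and aryl methyl ethers untouched.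

Step 6
Reactants: 13 1,4-bis[5-(3-methylbut-2-enyl)-1H-indol-3-yl]-2,3,5,6-tetramethoxybenzene
Product: 14 2,5-dimethoxy-3,6-bis[5-(3-methylbut-2-enyl)-1H-indol-3-yl]-1,4-benzoquinone
Conditions: (NH4)2Ce(NO3)6 (2.2 equiv), MeCN/H2O, 0 °C, short reaction time
Reagents that add atoms: water, O
Why: Oxidative demethylation of a para-dimethoxyarene by tetravalent cerium: the tetra-oxygenated central ring is the most electron-rich π-system, gives up two electrons in succession, is attacked by water at two para-related ipso carbons and expels two molecules of methanol to give the para-quinone, under cold and brief conditions that should spare the indoles and prenyl groups.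

Step 7
Reactants: 14 2,5-dimethoxy-3,6-bis[5-(3-methylbut-2-enyl)-1H-indol-3-yl]-1,4-benzoquinone
Product: 15 2-hydroxy-5-methoxy-3,6-bis[5-(3-methylbut-2-enyl)-1H-indol-3-yl]-1,4-benzoquinone
Conditions: 1 M aq. NaOH (1.1 equiv), THF, 0 °C to rt, argon; then 1 M HCl
Reagents that add atoms: sodium hydroxide, [Na+].[OH-]
Why: Addition–elimination at a vinylogous ester carbon (saponification of a methoxyquinone): hydroxide adds at a methoxy-bearing carbon and expels methoxide, the resulting hydroxyquinone anion is a vinylogous carboxylate that should resist a second attack at room temperature, and the two methoxy groups are equivalent by symmetry so that no regiochemical question arises.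

Step 8
Reactants: 15 2-hydroxy-5-methoxy-3,6-bis[5-(3-methylbut-2-enyl)-1H-indol-3-yl]-1,4-benzoquinone
Product: 16 hydroperoxycochliodinol (2-hydroperoxy-5-hydroxy-3,6-bis[5-(3-methylbut-2-enyl)-1H-indol-3-yl]-1,4-benzoquinone)
Conditions: 30% aq. H2O2 (10 equiv), LiOH (2.5 equiv), THF/H2O, 0 °C, dark; then cold 1 M HCl to pH 3
Reagents that add atoms: hydrogen peroxide, OO
Why: Proposed new method: nucleophilic vinylic substitution (addition–elimination) of the remaining vinylogous ester methoxide by hydroperoxide anion, which in excess H2O2 is the dominant base-derived nucleophile and, through the alpha effect, far more reactive than hydroxide, so that it should add at the methoxy-bearing quinone carbon and expel methoxide at 0 °C, where hydroxide exchange is slow, the product resting as its unreactive dianion until the cold acid quench; the closest known reaction types are the perhydrolysis of esters and acid chlorides to peroxy acids and the hydroxide or alkoxide exchange of methoxyquinones.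

**Compound list**

1 | 1,2,4,5-tetramethoxybenzene | COc1cc(OC)c(OC)cc1OC | starting material
2 | 3-iodo-1,2,4,5-tetramethoxybenzene | COc1cc(OC)c(OC)c(I)c1OC | intermediate
3 | 1,4-diiodo-2,3,5,6-tetramethoxybenzene | COc1c(I)c(OC)c(OC)c(I)c1OC | intermediate
4 | trimethylsilylacetylene | C#C[Si](C)(C)C | starting material
5 | 1-iodo-4-(trimethylsilylethynyl)-2,3,5,6-tetramethoxybenzene | COc1c(I)c(OC)c(OC)c(C#C[Si](C)(C)C)c1OC | intermediate
6 | 1,4-bis(trimethylsilylethynyl)-2,3,5,6-tetramethoxybenzene | COc1c(OC)c(C#C[Si](C)(C)C)c(OC)c(OC)c1C#C[Si](C)(C)C | intermediate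
7 | 2-bromo-4-iodoaniline | Nc1ccc(I)cc1Br | starting material
8 | prenylboronic acid pinacol ester | CC(C)=CCB1OC(C)(C)C(C)(C)O1 | starting material
9 | 2-bromo-4-(3-methylbut-2-enyl)aniline | Nc1ccc(CC=C(C)C)cc1Br | intermediate
10 | 5-(3-methylbut-2-enyl)-3-[2,3,5,6-tetramethoxy-4-(trimethylsilylethynyl)phenyl]-2-(trimethylsilyl)-1H-indole | COc1c(OC)c(-c2c([Si](C)(C)C)[nH]c3ccc(CC=C(C)C)cc23)c(OC)c(OC)c1C#C[Si](C)(C)C | intermediate
11 | 1,4-bis[5-(3-methylbut-2-enyl)-2-(trimethylsilyl)-1H-indol-3-yl]-2,3,5,6-tetramethoxybenzene | COc1c(OC)c(-c2c([Si](C)(C)C)[nH]c3ccc(CC=C(C)C)cc23)c(OC)c(OC)c1-c1c([Si](C)(C)C)[nH]c2ccc(CC=C(C)C)cc12 | intermediate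
12 | 5-(3-methylbut-2-enyl)-3-{2,3,5,6-tetramethoxy-4-[5-(3-methylbut-2-enyl)-1H-indol-3-yl]phenyl}-2-(trimethylsilyl)-1H-indole | COc1c(OC)c(-c2c[nH]c3ccc(CC=C(C)C)cc23)c(OC)c(OC)c1-c1c([Si](C)(C)C)[nH]c2ccc(CC=C(C)C)cc12 | intermediate
13 | 1,4-bis[5-(3-methylbut-2-enyl)-1H-indol-3-yl]-2,3,5,6-tetramethoxybenzene | COc1c(OC)c(-c2c[nH]c3ccc(CC=C(C)C)cc23)c(OC)c(OC)c1-c1c[nH]c2ccc(CC=C(C)C)cc12 | intermediate
14 | 2,5-dimethoxy-3,6-bis[5-(3-methylbut-2-enyl)-1H-indol-3-yl]-1,4-benzoquinone | COC1=C(c2c[nH]c3ccc(CC=C(C)C)cc23)C(=O)C(OC)=C(c2c[nH]c3ccc(CC=C(C)C)cc23)C1=O | intermediate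
15 | 2-hydroxy-5-methoxy-3,6-bis[5-(3-methylbut-2-enyl)-1H-indol-3-yl]-1,4-benzoquinone | COC1=C(c2c[nH]c3ccc(CC=C(C)C)cc23)C(=O)C(O)=C(c2c[nH]c3ccc(CC=C(C)C)cc23)C1=O | intermediate
16 | hydroperoxycochliodinol | CC(C)=CCc1ccc2[nH]cc(C3=C(O)C(=O)C(c4c[nH]c5ccc(CC=C(C)C)cc45)=C(OO)C3=O)c2c1 | target

**Totals and risks**

Total steps: 8. Longest linear sequence: 7 steps (steps 1, 2, 4, 5, 6, 7 and 8, from 1); step 3 is a one-step branch that joins at step 4.

Steps most likely to fail:

1. Step 8. The peroxide adduct may close to an epoxide instead of expelling methoxide (Weitz–Scheffer pathway). The hydroxyquinone ring may contract oxidatively (Hooker-type degradation). The anionic quinone may also resist attack, so that slow hydroxide exchange takes over. The fallback sets out from 15, comes back at 16, and uses only known reaction types. Excess NaOH in MeOH/H2O at reflux under argon, followed by HCl, should exchange the second methoxy group and give cochliodinol F1, the usual full saponification of bis(indolyl)dimethoxyquinones. One equivalent of TsCl with Et3N in CH2Cl2 at −20 °C should sulfonylate one oxygen of the dianion and give the cochliodinol mono-tosylate F2, because the monoanion that remains is the weaker nucleophile. O-sulfonylation of hydroxyquinones is known. The sulfonate is a vinylogous mixed anhydride. H2O2 with LiOH in THF/H2O at −20 °C, followed by a cold HCl quench, should displace tosylate and give 16. This parallels the preparation of peroxy acids from mixed anhydrides and the known displacement of quinone sulfonates by heteroatom nucleophiles, at a temperature where the degradations above are slow.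

2. Step 4. Insertion into alkyne carbons flanked by two methoxy groups may be slow. The orientation may erode if the bulk of the di-ortho-substituted aryl group rivals that of silicon. The second annulation may stall at 10. The fallback sets out from 8 and comes back at 14, bypassing steps 4 to 6. Commercial 5-bromoindole (Brc1ccc2[nH]ccc2c1) is coupled with 8 under the conditions of step 3 to give 5-(3-methylbut-2-enyl)-1H-indole F3. In AcOH/THF at rt, C3 of this indole adds to an unsubstituted carbon of commercial 2,5-dichloro-1,4-benzoquinone (O=C1C=C(Cl)C(=O)C=C1Cl). This acid-promoted conjugate addition is known for prenylated indoles and gives 2,5-dichloro-3-[5-(3-methylbut-2-enyl)-1H-indol-3-yl]benzene-1,4-diol F4. DDQ reoxidises it to 2,5-dichloro-3-[5-(3-methylbut-2-enyl)-1H-indol-3-yl]-1,4-benzoquinone F5. A second molecule of the indole adds at the last C–H position to give 2,5-dichloro-3,6-bis[5-(3-methylbut-2-enyl)-1H-indol-3-yl]benzene-1,4-diol F6. DDQ then gives 2,5-dichloro-3,6-bis[5-(3-methylbut-2-enyl)-1H-indol-3-yl]-1,4-benzoquinone F7. NaOMe in MeOH at rt replaces both chlorides by addition–elimination and delivers 14.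

3. Step 6. Single-electron oxidation of the free indoles, or cleavage at their C2–C3 bonds, may compete with oxidation of the central ring. Some ortho-quinone may also form. The fallback sets out from 13 and comes back at 14. Boc2O with catalytic DMAP in MeCN should give 1,4-bis[1-(tert-butoxycarbonyl)-5-(3-methylbut-2-enyl)indol-3-yl]-2,3,5,6-tetramethoxybenzene F8, whose acylated indoles are harder to oxidise. (NH4)2Ce(NO3)6 in MeCN/H2O at 0 °C should then give 2,5-dimethoxy-3,6-bis[1-(tert-butoxycarbonyl)-5-(3-methylbut-2-enyl)indol-3-yl]-1,4-benzoquinone F9. Catalytic K2CO3 in MeOH at rt removes both carbamates by methanolysis, and methoxide exchange at the quinone is degenerate, so 14 results.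

**Further compounds**

F1 | step 8 | cochliodinol (2,5-dihydroxy-3,6-bis[5-(3-methylbut-2-enyl)-1H-indol-3-yl]-1,4-benzoquinone) | CC(C)=CCc1ccc2[nH]cc(C3=C(O)C(=O)C(c4c[nH]c5ccc(CC=C(C)C)cc45)=C(O)C3=O)c2c1
F2 | step 8 | cochliodinol mono-tosylate (2-hydroxy-5-(4-methylphenylsulfonyloxy)-3,6-bis[5-(3-methylbut-2-enyl)-1H-indol-3-yl]-1,4-benzoquinone) | Cc1ccc(S(=O)(=O)OC2=C(c3c[nH]c4ccc(CC=C(C)C)cc34)C(=O)C(O)=C(c3c[nH]c4ccc(CC=C(C)C)cc34)C2=O)cc1
F3 | step 4 | 5-(3-methylbut-2-enyl)-1H-indole | CC(C)=CCc1ccc2[nH]ccc2c1
F4 | step 4 | 2,5-dichloro-3-[5-(3-methylbut-2-enyl)-1H-indol-3-yl]benzene-1,4-diol | Oc1cc(Cl)c(O)c(-c2c[nH]c3ccc(CC=C(C)C)cc23)c1Cl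
F5 | step 4 | 2,5-dichloro-3-[5-(3-methylbut-2-enyl)-1H-indol-3-yl]-1,4-benzoquinone | O=C1C=C(Cl)C(=O)C(c2c[nH]c3ccc(CC=C(C)C)cc23)=C1Cl
F6 | step 4 | 2,5-dichloro-3,6-bis[5-(3-methylbut-2-enyl)-1H-indol-3-yl]benzene-1,4-diol | Oc1c(Cl)c(-c2c[nH]c3ccc(CC=C(C)C)cc23)c(O)c(Cl)c1-c1c[nH]c2ccc(CC=C(C)C)cc12
F7 | step 4 | 2,5-dichloro-3,6-bis[5-(3-methylbut-2-enyl)-1H-indol-3-yl]-1,4-benzoquinone | O=C1C(Cl)=C(c2c[nH]c3ccc(CC=C(C)C)cc23)C(=O)C(Cl)=C1c1c[nH]c2ccc(CC=C(C)C)cc12
F8 | step 6 | 1,4-bis[1-(tert-butoxycarbonyl)-5-(3-methylbut-2-enyl)indol-3-yl]-2,3,5,6-tetramethoxybenzene | COc1c(OC)c(-c2cn(C(=O)OC(C)(C)C)c3ccc(CC=C(C)C)cc23)c(OC)c(OC)c1-c1cn(C(=O)OC(C)(C)C)c2ccc(CC=C(C)C)cc12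
F9 | step 6 | 2,5-dimethoxy-3,6-bis[1-(tert-butoxycarbonyl)-5-(3-methylbut-2-enyl)indol-3-yl]-1,4-benzoquinone | COC1=C(c2cn(C(=O)OC(C)(C)C)c3ccc(CC=C(C)C)cc23)C(=O)C(OC)=C(c2cn(C(=O)OC(C)(C)C)c3ccc(CC=C(C)C)cc23)C1=O
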